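Ring B is a 5-methylresorcinol acylated at C1' whose two flanking oxygens, O-2' and O-6', must end up different (phenol and acetate). The plan therefore builds ring B from acyclic pieces by a thermal cyclobutenone/siloxyalkyne benzannulation: 3-methylcyclobutenone and an ynol silyl ether whose remote alkyne carbon already carries ring A deliver, in one operation, the arene with C1' between a free hydroxyl (O-2') and a silyl ether (O-6') and the methyl at C4'. The benzophenone carbonyl is held at the carbinol level inside a phthalide so that the alkyne stays electron-rich; after the annulation it is oxidised, the phenol acetylated and both silyl ethers removed together.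

Key step: step 8

Remark on numbering and stereochemistry: ring B carbons are C1' (carbonyl-bearing) to C6' (C2' hydroxyl, C4' methyl, C6' acetate), lactones are numbered as 2-benzofuran-1(3H)-ones, every C3-stereogenic intermediate is racemic, and the target is achiral.

Step 1
Reactants: 1 methyl 3,5-dihydroxybenzoate
Product: 3 methyl 2-formyl-3,5-dihydroxybenzoate, via iminium chloride 2 (not isolated)
Conditions: POCl3, DMF, MeCN, 0 °C → rt; then H2O, 50 °C
Reagents that add atoms: N,N-dimethylformamide CN(C)C=O; water O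
Why: Vilsmeier–Haack formylation, in which the chloroiminium ion attacks the resorcinol ring at C2 (ortho to one hydroxyl, para to the other, and equivalent to C6 by symmetry), so a single aldehyde should result and the future benzophenone carbon is placed unambiguously between the ester and an oxygen.

Step 2
Reactants: 3 methyl 2-formyl-3,5-dihydroxybenzoate
Product: 4 methyl 2-formyl-3-hydroxy-5-[(triisopropylsilyl)oxy]benzoate
Conditions: i-Pr3SiCl (1.05 equiv), imidazole, CH2Cl2, 0 °C
Reagents that add atoms: chlorotriisopropylsilane CC(C)[Si](Cl)(C(C)C)C(C)C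
Why: Selective phenol silylation, since the C5 hydroxyl para to the formyl group is the more acidic and accessible one, whereas the C3 hydroxyl is hydrogen-bonded to the aldehyde and shielded from the bulky silyl chloride.

Step 3
Reactants: 4 methyl 2-formyl-3-hydroxy-5-[(triisopropylsilyl)oxy]benzoate
Product: 5 methyl 2-formyl-3-methoxy-5-[(triisopropylsilyl)oxy]benzoate
Conditions: MeOH, PPh3, DIAD, THF, 0 °C → rt
Reagents that add atoms: methanol CO
Why: Mitsunobu etherification, which methylates the acidic salicylaldehyde-type phenol under neutral conditions and so spares the aryl silyl ether para to the aldehyde, a group that carbonate bases could cleave or scramble.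

Step 4
Reactants: 6 ethynyltrimethylsilane
Product: 9 triisopropyl{[(trimethylsilyl)ethynyl]oxy}silane, via lithium acetylide 7 (not isolated), via lithium ynolate 8 (not isolated)
Conditions: n-BuLi, THF, −78 °C; LiOOt-Bu (from t-BuOOH, LiN(SiMe3)2), −78 → 0 °C; i-Pr3SiOTf, −78 °C
Reagents that add atoms: tert-butyl hydroperoxide CC(C)(C)OO; triisopropylsilyl trifluoromethanesulfonate CC(C)[Si](OS(=O)(=O)C(F)(F)F)(C(C)C)C(C)C
Why: Oxidation of a lithium acetylide by lithium tert-butyl peroxide (Julia-type electrophilic oxygen transfer, the standard entry to siloxyalkynes from terminal alkynes) gives the ynolate, which the bulky silyl triflate should trap on oxygen because the carbon terminus already carries a silyl group.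

Step 5
Reactants: 9 triisopropyl{[(trimethylsilyl)ethynyl]oxy}silane
Product: 10 (ethynyloxy)triisopropylsilane
Conditions: K2CO3 (cat.), MeOH, 0 °C, short contact; pentane extraction, used at once as a solution
Reagents that add atoms: none
Why: Methanolysis of an alkynyl–SiMe3 bond, in which methoxide should attack the small trimethylsilyl group far faster than the hindered triisopropylsilyl group on oxygen, the reaction being kept cold and short to protect the ynol ether.

Step 6
Reactants: 10 (ethynyloxy)triisopropylsilane; 5 methyl 2-formyl-3-methoxy-5-[(triisopropylsilyl)oxy]benzoate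
Product: 13 rac-4-methoxy-6-[(triisopropylsilyl)oxy]-3-{[(triisopropylsilyl)oxy]ethynyl}-2-benzofuran-1(3H)-one, via lithium silyloxyacetylide 11 (not isolated), via lithium alkoxide 12 (not isolated)
Conditions: n-BuLi, THF, −78 °C; then aldehyde, −78 → −20 °C; pH 7 phosphate buffer
Reagents that add atoms: none
Why: 1,2-Addition of a lithium acetylide (the silyloxy analogue of lithium ethoxyacetylide) to the aldehyde, followed by 5-exo-trig acyl substitution of the alkoxide on the neighbouring methyl ester to close the phthalide; C3 forms as a racemate, which suffices because this centre is oxidised to the ketone in step 9.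

Step 7
Reactants: 14 3-ethoxycyclobut-2-en-1-one
Product: 16 3-methylcyclobut-2-en-1-one, via lithium cyclobutenolate 15 (not isolated)
Conditions: MeLi, Et2O, −78 °C; then 1 M HCl, 0 °C; used as a toluene solution
Reagents that add atoms: methyllithium [Li]C
Why: 1,2-Addition of methyllithium to the vinylogous ester followed by acid hydrolysis of the enol ether with loss of ethanol (carbonyl transposition), the established route from 3-ethoxycyclobutenone to 3-substituted cyclobutenones.

Step 8
Reactants: 16 3-methylcyclobut-2-en-1-one; 13 rac-4-methoxy-6-[(triisopropylsilyl)oxy]-3-{[(triisopropylsilyl)oxy]ethynyl}-2-benzofuran-1(3H)-one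
Product: 21 rac-3-{2-hydroxy-4-methyl-6-[(triisopropylsilyl)oxy]phenyl}-4-methoxy-6-[(triisopropylsilyl)oxy]-2-benzofuran-1(3H)-one, via vinylketene 17 (not isolated), via vinylcyclobutenone 18 (not isolated), via dienylketene 19 (not isolated), via cyclohexadienone 20 (not isolated)
Conditions: cyclobutenone (2 equiv), PhMe, sealed tube, 80 °C then 110 °C
Reagents that add atoms: none
Why: Thermal four-electron electrocyclic opening of 16 gives vinylketene 17, which adds in a [2+2] sense to the electron-rich ynol ether 13, the ketene carbonyl carbon bonding to the alkyne carbon that carries ring A (remote from oxygen), to give 18; four-electron opening of 18 to dienylketene 19 and six-electron electrocyclisation give cyclohexadienone 20, which enolises to the phenol. The closest known reaction type is the Danheiser benzannulation of cyclobutenones with triisopropylsilyloxyalkynes, which gives resorcinol monosilyl ethers. Ring B is closed by the thermal six-electron (disrotatory) electrocyclisation of the dienylketene, which forms C2'–C3' after the cycloaddition has formed C1'–C2' and C5'–C6'. No new stereocentre remains: C3 of the lactone is a racemic spectator and the transient centre of 18 is lost on ring opening. The step needs regiocontrol, which the polarisation of the ynol ether secures (its nucleophilic carbon attacks the ketene carbonyl carbon), so that C1' lies between the new hydroxyl O-2' and the silyl ether O-6' and the methyl group lands at C4'. The bulky triisopropylsilyl group should slow the 1,3-shift of silicon from oxygen to carbon at these temperatures, and carrying the future ketone as a lactone carbinol keeps the alkyne electron-rich.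

Step 9
Reactants: 21 rac-3-{2-hydroxy-4-methyl-6-[(triisopropylsilyl)oxy]phenyl}-4-methoxy-6-[(triisopropylsilyl)oxy]-2-benzofuran-1(3H)-one
Product: 23 2-{2-hydroxy-4-methyl-6-[(triisopropylsilyl)oxy]benzoyl}-3-methoxy-5-[(triisopropylsilyl)oxy]benzoic acid, via lactol 22 (not isolated)
Conditions: DDQ (1.3 equiv), CH2Cl2/H2O (10:1), 0 °C → rt
Reagents that add atoms: water O
Why: DDQ benzylic oxidation, in which hydride is taken from the doubly benzylic C3–H (activated by the free ortho phenol of ring B through a quinone methide and by the para silyloxy and ortho methoxy groups of ring A) and water captures the cation as the lactol, which opens to the hydrogen-bonded 2-hydroxybenzophenone acid and removes the racemic centre.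

Step 10
Reactants: 23 2-{2-hydroxy-4-methyl-6-[(triisopropylsilyl)oxy]benzoyl}-3-methoxy-5-[(triisopropylsilyl)oxy]benzoic acid
Product: 24 methyl 2-{2-hydroxy-4-methyl-6-[(triisopropylsilyl)oxy]benzoyl}-3-methoxy-5-[(triisopropylsilyl)oxy]benzoate
Conditions: MeI, KHCO3, DMF, rt
Reagents that add atoms: iodomethane CI
Why: SN2 O-alkylation of the carboxylate, bicarbonate deprotonating only the acid so that the open-chain (normal) methyl ester forms while the ketone-chelated phenol stays free.

Step 11
Reactants: 24 methyl 2-{2-hydroxy-4-methyl-6-[(triisopropylsilyl)oxy]benzoyl}-3-methoxy-5-[(triisopropylsilyl)oxy]benzoate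
Product: 25 methyl 2-{2-acetoxy-4-methyl-6-[(triisopropylsilyl)oxy]benzoyl}-3-methoxy-5-[(triisopropylsilyl)oxy]benzoate
Conditions: Ac2O, pyridine, DMAP (cat.), CH2Cl2, rt
Reagents that add atoms: acetic anhydride CC(=O)OC(C)=O
Why: DMAP-catalysed acylation of the only free hydroxyl, the second ring B oxygen still being masked as its silyl ether, which is how the two otherwise equivalent oxygens are told apart.

Step 12
Reactants: 25 methyl 2-{2-acetoxy-4-methyl-6-[(triisopropylsilyl)oxy]benzoyl}-3-methoxy-5-[(triisopropylsilyl)oxy]benzoate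
Product: 26 penibenzophenone C, methyl 2-(2-acetoxy-6-hydroxy-4-methylbenzoyl)-5-hydroxy-3-methoxybenzoate
Conditions: Bu4NF, AcOH (1:1), THF, 0 °C
Reagents that add atoms: none
Why: Fluoride cleavage of both aryl silyl ethers under acetic acid buffering, so that each liberated phenoxide is protonated at once and the aryl acetate is neither hydrolysed nor transferred; ring B is symmetric about the C1'–C4' axis, so the monoacetate is a single compound.

Compound list
1 | methyl 3,5-dihydroxybenzoate | COC(=O)c1cc(O)cc(O)c1 | starting material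
2 | N-[2,4-dihydroxy-6-(methoxycarbonyl)benzylidene]-N-methylmethanaminium chloride | COC(=O)c1cc(O)cc(O)c1C=[N+](C)C.[Cl-] | intermediate (not isolated)
3 | methyl 2-formyl-3,5-dihydroxybenzoate | COC(=O)c1cc(O)cc(O)c1C=O | intermediate
4 | methyl 2-formyl-3-hydroxy-5-[(triisopropylsilyl)oxy]benzoate | COC(=O)c1cc(O[Si](C(C)C)(C(C)C)C(C)C)cc(O)c1C=O | intermediate
5 | methyl 2-formyl-3-methoxy-5-[(triisopropylsilyl)oxy]benzoate | COC(=O)c1cc(O[Si](C(C)C)(C(C)C)C(C)C)cc(OC)c1C=O | intermediate
6 | ethynyltrimethylsilane | C#C[Si](C)(C)C | starting material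
7 | lithium (trimethylsilyl)acetylide | [Li]C#C[Si](C)(C)C | intermediate (not isolated)
8 | lithium 2-(trimethylsilyl)ethynolate | [Li+].[O-]C#C[Si](C)(C)C | intermediate (not isolated)
9 | triisopropyl{[(trimethylsilyl)ethynyl]oxy}silane | C[Si](C)(C)C#CO[Si](C(C)C)(C(C)C)C(C)C | intermediate
10 | (ethynyloxy)triisopropylsilane | C#CO[Si](C(C)C)(C(C)C)C(C)C | intermediate
11 | lithium [(triisopropylsilyl)oxy]acetylide | [Li]C#CO[Si](C(C)C)(C(C)C)C(C)C | intermediate (not isolated)
12 | lithium alkoxide of methyl 2-{1-hydroxy-3-[(triisopropylsilyl)oxy]prop-2-yn-1-yl}-3-methoxy-5-[(triisopropylsilyl)oxy]benzoate (racemic) | [Li+].[O-]C(C#CO[Si](C(C)C)(C(C)C)C(C)C)c1c(OC)cc(O[Si](C(C)C)(C(C)C)C(C)C)cc1C(=O)OC | intermediate (not isolated)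
13 | rac-4-methoxy-6-[(triisopropylsilyl)oxy]-3-{[(triisopropylsilyl)oxy]ethynyl}-2-benzofuran-1(3H)-one | O=C1OC(C#CO[Si](C(C)C)(C(C)C)C(C)C)c2c(OC)cc(O[Si](C(C)C)(C(C)C)C(C)C)cc12 | intermediate (precursor of the key step)
14 | 3-ethoxycyclobut-2-en-1-one | CCOC1=CC(=O)C1 | starting material
15 | lithium 3-ethoxy-1-methylcyclobut-2-en-1-olate (racemic) | [Li+].[O-]C1(C)C=C(OCC)C1 | intermediate (not isolated)
16 | 3-methylcyclobut-2-en-1-one | CC1=CC(=O)C1 | intermediate
17 | 3-methylbuta-1,3-dien-1-one (isopropenylketene) | C=C(C)C=C=O | intermediate (not isolated)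
18 | 4-methoxy-3-[4-oxo-3-(prop-1-en-2-yl)-2-(triisopropylsilyloxy)cyclobut-1-en-1-yl]-6-[(triisopropylsilyl)oxy]-2-benzofuran-1(3H)-one (racemic, mixture of diastereomers) | O=C1C(C2OC(=O)c3cc(O[Si](C(C)C)(C(C)C)C(C)C)cc(OC)c23)=C(O[Si](C(C)C)(C(C)C)C(C)C)C1C(C)=C | intermediate (not isolated)
19 | rac-4-methoxy-3-[5-methyl-1-oxo-3-(triisopropylsilyloxy)hexa-1,3,5-trien-2-yl]-6-[(triisopropylsilyl)oxy]-2-benzofuran-1(3H)-one | O=C=C(C1OC(=O)c2cc(O[Si](C(C)C)(C(C)C)C(C)C)cc(OC)c12)C(O[Si](C(C)C)(C(C)C)C(C)C)=CC(C)=C | intermediate (not isolated)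
20 | rac-4-methoxy-3-[4-methyl-6-oxo-2-(triisopropylsilyloxy)cyclohexa-1,3-dien-1-yl]-6-[(triisopropylsilyl)oxy]-2-benzofuran-1(3H)-one | O=C1CC(C)=CC(O[Si](C(C)C)(C(C)C)C(C)C)=C1C2OC(=O)c3cc(O[Si](C(C)C)(C(C)C)C(C)C)cc(OC)c23 | intermediate (not isolated)
21 | rac-3-{2-hydroxy-4-methyl-6-[(triisopropylsilyl)oxy]phenyl}-4-methoxy-6-[(triisopropylsilyl)oxy]-2-benzofuran-1(3H)-one | O=C1OC(c2c(O)cc(C)cc2O[Si](C(C)C)(C(C)C)C(C)C)c2c(OC)cc(O[Si](C(C)C)(C(C)C)C(C)C)cc12 | intermediate (product of the key step)
22 | rac-3-hydroxy-3-{2-hydroxy-4-methyl-6-[(triisopropylsilyl)oxy]phenyl}-4-methoxy-6-[(triisopropylsilyl)oxy]-2-benzofuran-1(3H)-one | O=C1OC(O)(c2c(O)cc(C)cc2O[Si](C(C)C)(C(C)C)C(C)C)c2c(OC)cc(O[Si](C(C)C)(C(C)C)C(C)C)cc12 | intermediate (not isolated)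
23 | 2-{2-hydroxy-4-methyl-6-[(triisopropylsilyl)oxy]benzoyl}-3-methoxy-5-[(triisopropylsilyl)oxy]benzoic acid | OC(=O)c1cc(O[Si](C(C)C)(C(C)C)C(C)C)cc(OC)c1C(=O)c1c(O)cc(C)cc1O[Si](C(C)C)(C(C)C)C(C)C | intermediate
24 | methyl 2-{2-hydroxy-4-methyl-6-[(triisopropylsilyl)oxy]benzoyl}-3-methoxy-5-[(triisopropylsilyl)oxy]benzoate | COC(=O)c1cc(O[Si](C(C)C)(C(C)C)C(C)C)cc(OC)c1C(=O)c1c(O)cc(C)cc1O[Si](C(C)C)(C(C)C)C(C)C | intermediate
25 | methyl 2-{2-acetoxy-4-methyl-6-[(triisopropylsilyl)oxy]benzoyl}-3-methoxy-5-[(triisopropylsilyl)oxy]benzoate | COC(=O)c1cc(O[Si](C(C)C)(C(C)C)C(C)C)cc(OC)c1C(=O)c1c(OC(C)=O)cc(C)cc1O[Si](C(C)C)(C(C)C)C(C)C | intermediate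
26 | penibenzophenone C, methyl 2-(2-acetoxy-6-hydroxy-4-methylbenzoyl)-5-hydroxy-3-methoxybenzoate | COC(=O)c1cc(O)cc(OC)c1C(=O)c1c(O)cc(C)cc1OC(C)=O | target

Total step count: 12. Longest linear sequence: 9 steps (1 → 3 → 4 → 5 → 13 → 21 → 23 → 24 → 25 → 26, that is steps 1, 2, 3, 6, 8, 9, 10, 11, 12).

Steps most likely to fail

Step 6. What may go wrong: loss or transfer of the ynol silyl group when the siloxyacetylene is metalated (attack at silicon, silyl scrambling), and base-induced propargyl-to-allenyl isomerisation of the acidic C3–H of the new lactone by the lithium methoxide released on ring closure. Fallback, which also makes steps 4 and 5 unnecessary: set out from 5 and bring in the ynol oxygen after the C–C bond. HC≡CMgBr is added in THF at −78 °C and the magnesium alkoxide is silylated in the cold (Me3SiOTf) before it can lactonise, to give methyl 3-methoxy-5-[(triisopropylsilyl)oxy]-2-{1-[(trimethylsilyl)oxy]prop-2-yn-1-yl}benzoate F1. The terminal alkyne is then converted into the ynol silyl ether by the acetylide oxidation of step 4 (LiN(SiMe3)2; LiOOt-Bu; i-Pr3SiOTf) to give methyl 3-methoxy-5-[(triisopropylsilyl)oxy]-2-{3-[(triisopropylsilyl)oxy]-1-[(trimethylsilyl)oxy]prop-2-yn-1-yl}benzoate F2. Brief methanolysis of the labile secondary trimethylsilyl ether (K2CO3 cat., MeOH, −20 °C) frees the alcohol, which closes onto the methyl ester, and the route is rejoined at 13.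

Step 8. What may go wrong: heterolysis of the propargylic lactone C–O bond under the electron push of the ynol ether (ionisation instead of cycloaddition), migration of silicon from oxygen to carbon on prolonged heating, or a [2+2] addition at the hindered alkyne carbon that is too slow, so that the vinylketene dimerises. Fallback: set out from 5 and take ring B from a preformed arene. Orcinol is converted (MOMCl, i-Pr2NEt) into 1,3-bis(methoxymethoxy)-5-methylbenzene F3, which is lithiated between its two oxygens (n-BuLi, THF, 0 °C) and added to 5 at −78 °C; the alkoxide lactonises to rac-3-[2,6-bis(methoxymethoxy)-4-methylphenyl]-4-methoxy-6-[(triisopropylsilyl)oxy]-2-benzofuran-1(3H)-one F4. Both acetals are removed (HCl, MeOH, rt) to give rac-3-(2,6-dihydroxy-4-methylphenyl)-4-methoxy-6-[(triisopropylsilyl)oxy]-2-benzofuran-1(3H)-one F5. Its two equivalent hydroxyls are monosilylated (i-Pr3SiOTf 1 equiv, 2,6-lutidine, CH2Cl2, −78 °C; bis-silylated and unreacted material recycled), which rejoins the route at 21.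

Step 9. What may go wrong: hydride abstraction at the crowded C3–H may be too slow (the C–H bond is poorly aligned with ring B), so that DDQ instead over-oxidises the electron-rich phenol. Fallback: set out from 21 and change from hydride abstraction to radical halogenation on the acetate. The phenol is acetylated (Ac2O, pyridine, DMAP) to rac-3-{2-acetoxy-4-methyl-6-[(triisopropylsilyl)oxy]phenyl}-4-methoxy-6-[(triisopropylsilyl)oxy]-2-benzofuran-1(3H)-one F6. Wohl–Ziegler bromination of the lactone C–H (NBS, (PhCO2)2 cat., PhCF3, 80 °C) should give rac-3-bromo-3-{2-acetoxy-4-methyl-6-[(triisopropylsilyl)oxy]phenyl}-4-methoxy-6-[(triisopropylsilyl)oxy]-2-benzofuran-1(3H)-one F7, which is hydrolysed without isolation (THF/H2O, NaHCO3) to 2-{2-acetoxy-4-methyl-6-[(triisopropylsilyl)oxy]benzoyl}-3-methoxy-5-[(triisopropylsilyl)oxy]benzoic acid F8. Esterification (MeI, KHCO3, DMF) rejoins the route at 25.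

Further compounds
F1 | step 6 | methyl 3-methoxy-5-[(triisopropylsilyl)oxy]-2-{1-[(trimethylsilyl)oxy]prop-2-yn-1-yl}benzoate (racemic) | COC(=O)c1cc(O[Si](C(C)C)(C(C)C)C(C)C)cc(OC)c1C(O[Si](C)(C)C)C#C
F2 | step 6 | methyl 3-methoxy-5-[(triisopropylsilyl)oxy]-2-{3-[(triisopropylsilyl)oxy]-1-[(trimethylsilyl)oxy]prop-2-yn-1-yl}benzoate (racemic) | COC(=O)c1cc(O[Si](C(C)C)(C(C)C)C(C)C)cc(OC)c1C(O[Si](C)(C)C)C#CO[Si](C(C)C)(C(C)C)C(C)C
F3 | step 8 | 1,3-bis(methoxymethoxy)-5-methylbenzene | COCOc1cc(C)cc(OCOC)c1
F4 | step 8 | rac-3-[2,6-bis(methoxymethoxy)-4-methylphenyl]-4-methoxy-6-[(triisopropylsilyl)oxy]-2-benzofuran-1(3H)-one | O=C1OC(c2c(OCOC)cc(C)cc2OCOC)c2c(OC)cc(O[Si](C(C)C)(C(C)C)C(C)C)cc12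
F5 | step 8 | rac-3-(2,6-dihydroxy-4-methylphenyl)-4-methoxy-6-[(triisopropylsilyl)oxy]-2-benzofuran-1(3H)-one | O=C1OC(c2c(O)cc(C)cc2O)c2c(OC)cc(O[Si](C(C)C)(C(C)C)C(C)C)cc12
F6 | step 9 | rac-3-{2-acetoxy-4-methyl-6-[(triisopropylsilyl)oxy]phenyl}-4-methoxy-6-[(triisopropylsilyl)oxy]-2-benzofuran-1(3H)-one | O=C1OC(c2c(OC(C)=O)cc(C)cc2O[Si](C(C)C)(C(C)C)C(C)C)c2c(OC)cc(O[Si](C(C)C)(C(C)C)C(C)C)cc12
F7 | step 9 | rac-3-bromo-3-{2-acetoxy-4-methyl-6-[(triisopropylsilyl)oxy]phenyl}-4-methoxy-6-[(triisopropylsilyl)oxy]-2-benzofuran-1(3H)-one | O=C1OC(Br)(c2c(OC(C)=O)cc(C)cc2O[Si](C(C)C)(C(C)C)C(C)C)c2c(OC)cc(O[Si](C(C)C)(C(C)C)C(C)C)cc12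
F8 | step 9 | 2-{2-acetoxy-4-methyl-6-[(triisopropylsilyl)oxy]benzoyl}-3-methoxy-5-[(triisopropylsilyl)oxy]benzoic acid | OC(=O)c1cc(O[Si](C(C)C)(C(C)C)C(C)C)cc(OC)c1C(=O)c1c(OC(C)=O)cc(C)cc1O[Si](C(C)C)(C(C)C)C(C)C
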